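**Assumption (one line):** positions are named by prostanoid numbering (C1 = ester carbon, ring = C8–C12, C20 = chain methyl); (−)-sparteine is taken to give the (S)-configured α-lithio carbamate, so that 1,2-migration with inversion leads to the (R)-allylboron reagent.

## Retrosynthetic overview

- Endgame: the C9 ketone comes from a silyl-protected C9 carbinol (oxidation last), the C7 acetate from the free C7 alcohol.
- Key disconnection C12–C13: the homoallylic tertiary carbinol C12(OH)–C13H2–C14=C15 (Z) is an allylboration retron; it is opened to a C12 ketone (β-hydroxy enone) and enantiopure (R)-oct-1-en-3-ylboronic acid.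
- Enabling feature: O7 and O12 are 1,3-related (O7–C7–C8–C12–O12) and cis on the cyclopentene, so one boron atom bound to O7 can bridge to O12 in a six-membered 1,3,2-dioxaborinane while its allyl group reaches C12.
- C7–C8 comes from a syn-selective titanium-enolate aldol of (S)-3-chloro-4-silyloxycyclopent-2-enone with methyl (Z)-7-oxohept-5-enoate; the boron reagent comes from hexan-1-ol by lithiation–borylation.
- Rings: the cyclopentene is bought as (R)-4-silyloxycyclopent-2-enone and adjusted by α-chlorination and 1,3-oxygen transposition; no carbocycle is formed, and the only ring made is the temporary dioxaborinane of the key step, opened on work-up.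

Key step: step 15

## Route

**Ring fragment**

Step 1
Reactants: 1 (R)-4-[(tert-butyldimethylsilyl)oxy]cyclopent-2-en-1-one
Product: 2 (R)-4-[(tert-butyldimethylsilyl)oxy]-2-chlorocyclopent-2-en-1-one
Conditions: PhICl2, pyridine, CH2Cl2, 0 °C to rt
Reagents that add atoms: (dichloroiodo)benzene, ClI(Cl)c1ccccc1
Why: α-Halogenation of an enone (net substitution of the α-vinylic hydrogen by electrophilic chlorine in the presence of pyridine) should touch only the enone C–H and leave the silyl ether and the C4 stereocentre unchanged.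

Step 2
Reactants: 2 (R)-4-[(tert-butyldimethylsilyl)oxy]-2-chlorocyclopent-2-en-1-one
Product: 3 (1S,4R)-4-[(tert-butyldimethylsilyl)oxy]-2-chlorocyclopent-2-en-1-ol (cis)
Conditions: NaBH4, CeCl3·7H2O, MeOH, −78 °C
Reagents that add atoms: none
Why: Luche 1,2-reduction, in which hydride should add to the carbonyl face anti to the C4 silyloxy group and so give the cis-1,4 relationship (new carbinol centre 1S, the future C9).

Step 3
Reactants: 3 (1S,4R)-4-[(tert-butyldimethylsilyl)oxy]-2-chlorocyclopent-2-en-1-ol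
Product: 4 tert-butyl{[(1S,4R)-4-[(tert-butyldimethylsilyl)oxy]-2-chlorocyclopent-2-en-1-yl]oxy}diphenylsilane
Conditions: TBDPSCl, imidazole, DMF, rt
Reagents that add atoms: tert-butyl(chloro)diphenylsilane, CC(C)(C)[Si](Cl)(c1ccccc1)c1ccccc1
Why: Imidazole-promoted silylation of a secondary alcohol under non-alkoxide conditions, which avoids 1,3-silyl migration between the two cis oxygens.

Step 4
Reactants: 4 tert-butyl{[(1S,4R)-4-[(tert-butyldimethylsilyl)oxy]-2-chlorocyclopent-2-en-1-yl]oxy}diphenylsilane
Product: 5 (1R,4S)-4-[(tert-butyldiphenylsilyl)oxy]-3-chlorocyclopent-2-en-1-ol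
Conditions: CSA (cat.), MeOH/CH2Cl2, 0 °C
Reagents that add atoms: none
Why: Acid-catalysed methanolysis of silyl ethers, selective because a secondary TBS ether is cleaved far faster than a TBDPS ether.

Step 5
Reactants: 5 (1R,4S)-4-[(tert-butyldiphenylsilyl)oxy]-3-chlorocyclopent-2-en-1-ol
Product: 6 (S)-4-[(tert-butyldiphenylsilyl)oxy]-3-chlorocyclopent-2-en-1-one
Conditions: Dess–Martin periodinane, NaHCO3, CH2Cl2, 0 °C to rt
Reagents that add atoms: none
Why: Dess–Martin oxidation of the allylic alcohol completes the 1,3-oxygen transposition, placing the ketone at the future C12 and leaving the silyloxy carbon (future C9) as the only stereocentre.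

**C1–C7 aldehyde**

Step 6
Reactants: 7 hex-5-ynoic acid
Product: 9 7-hydroxyhept-5-ynoic acid, via dilithiated acid 8 (not isolated)
Conditions: n-BuLi (2.2 equiv), THF/DMPU, −78 to 0 °C; (CH2O)n, 0 °C to rt; aq. HCl
Reagents that add atoms: formaldehyde (as paraformaldehyde), C=O
Why: Hydroxymethylation of a lithium acetylide, the carboxylate being protected as its lithium salt in the dianion.

Step 7
Reactants: 9 7-hydroxyhept-5-ynoic acid
Product: 10 methyl 7-hydroxyhept-5-ynoate
Conditions: MeOH, H2SO4 (cat.), rt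
Reagents that add atoms: methanol, CO
Why: Fischer esterification, to which the propargylic alcohol is inert.

Step 8
Reactants: 10 methyl 7-hydroxyhept-5-ynoate
Product: 11 methyl (Z)-7-hydroxyhept-5-enoate
Conditions: H2 (1 atm), Lindlar catalyst, quinoline, EtOAc, rt
Reagents that add atoms: none
Why: Lindlar semi-hydrogenation delivers both hydrogens to one face of the alkyne and so should set the Z C5=C6 alkene.

Step 9
Reactants: 11 methyl (Z)-7-hydroxyhept-5-enoate
Product: 12 methyl (Z)-7-oxohept-5-enoate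
Conditions: Dess–Martin periodinane, NaHCO3, CH2Cl2, 0 °C; used at once
Reagents that add atoms: none
Why: Buffered Dess–Martin oxidation of an allylic alcohol is neutral enough that the Z-enal should not isomerise before use.

**Aldol union**

Step 10
Reactants: 6 (S)-4-[(tert-butyldiphenylsilyl)oxy]-3-chlorocyclopent-2-en-1-one; 12 methyl (Z)-7-oxohept-5-enoate
Product: 15 methyl (5Z,7S)-7-[(1S,5S)-5-[(tert-butyldiphenylsilyl)oxy]-4-chloro-2-oxocyclopent-3-en-1-yl]-7-hydroxyhept-5-enoate, via lithium enolate 13 (not isolated), via titanium enolate 14 (not isolated)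
Conditions: LDA, THF, −78 °C; ClTi(OiPr)3, −78 to −45 °C; 12, −78 °C; aq. NH4Cl
Reagents that add atoms: none
Why: Kinetic deprotonation at the only α'-CH2 gives the ring-locked (E)-enolate 13, and its triisopropoxytitanium derivative 14 is expected to add in the syn (erythro) sense that titanium enolates show irrespective of enolate geometry (titanium-enolate aldol addition), with the aldehyde approaching anti to the neighbouring silyloxy group, which sets C8 trans to C9–O and C7 as (S).

**Boron reagent**

Step 11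
Reactants: 16 hexan-1-ol
Product: 17 hexyl N,N-diisopropylcarbamate
Conditions: iPr2NCOCl, Et3N, CH2Cl2, reflux
Reagents that add atoms: N,N-diisopropylcarbamoyl chloride, CC(C)N(C(C)C)C(Cl)=O
Why: O-Carbamoylation of a primary alcohol installs the directing and leaving group for asymmetric α-lithiation.

Step 12
Reactants: 17 hexyl N,N-diisopropylcarbamate; 18 4,4,5,5-tetramethyl-2-vinyl-1,3,2-dioxaborolane
Product: 21 (R)-4,4,5,5-tetramethyl-2-(oct-1-en-3-yl)-1,3,2-dioxaborolane, via lithiated carbamate 19 (not isolated), via boronate complex 20 (not isolated)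
Conditions: s-BuLi, (−)-sparteine, Et2O, −78 °C; 18, −78 °C; MgBr2·OEt2, −78 °C to reflux
Reagents that add atoms: none
Why: Sparteine-mediated asymmetric α-lithiation of the O-alkyl carbamate is expected to give the (S)-organolithium 19, which is borylated by 18 with retention to the ate complex 20 and then undergoes a Matteson-type 1,2-metallate rearrangement (vinyl migration with inversion, loss of the carbamate), so that the boron-bearing stereocentre of 21 should be (R) (lithiation–borylation).

Step 13
Reactants: 21 (R)-4,4,5,5-tetramethyl-2-(oct-1-en-3-yl)-1,3,2-dioxaborolane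
Product: 22 potassium (R)-trifluoro(oct-1-en-3-yl)borate
Conditions: KHF2 (aq.), MeOH, rt
Reagents that add atoms: potassium hydrogen difluoride, [K+].F[H-]F
Why: Conversion of a pinacol boronate into its trifluoroborate salt removes the non-exchangeable pinacol ligand without touching the C–B stereocentre.

Step 14
Reactants: 22 potassium (R)-trifluoro(oct-1-en-3-yl)borate
Product: 23 (R)-oct-1-en-3-ylboronic acid
Conditions: silica gel, H2O/EtOAc, rt, Ar; organic phase dried and used at once
Reagents that add atoms: water, O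
Why: Fluorophile-driven hydrolysis of an organotrifluoroborate on silica gives the free boronic acid under neutral conditions, and oxygen-ligated allylboron species should resist 1,3-boratropic shift at room temperature.

**Key step and endgame**

Step 15
Reactants: 15 methyl (5Z,7S)-7-[(1S,5S)-5-[(tert-butyldiphenylsilyl)oxy]-4-chloro-2-oxocyclopent-3-en-1-yl]-7-hydroxyhept-5-enoate; 23 (R)-oct-1-en-3-ylboronic acid
Product: 26 methyl (5Z,7S)-7-[(1S,2S,5S)-5-[(tert-butyldiphenylsilyl)oxy]-4-chloro-2-hydroxy-2-[(2Z)-oct-2-en-1-yl]cyclopent-3-en-1-yl]-7-hydroxyhept-5-enoate, via tethered boronate 24 (not isolated), via cyclic borate 25 (not isolated)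
Conditions: 4 Å MS, CH2Cl2, −40 to 0 °C, Ar; then aq. NaHCO3, 0 °C
Reagents that add atoms: none
Why: The boronic acid esterifies the C7 hydroxyl to give 24, the C12 carbonyl oxygen then binds the boron, and the allyl group is transferred through a six-membered chair (B, O12, C12, C13, C14, C15) with allylic transposition, so that the former =CH2 carbon becomes C13 bonded to C12 and the C14=C15 alkene is created; the closest known reaction types are the hydroxyl-directed allylboration of β-hydroxy ketones by exchangeable allylboron esters and the 1,3-chirality transfer of α-substituted allylboron reagents. The only ring closed is the temporary 1,3,2-dioxaborinane of 25 (B, O7, C7, C8, C12, O12), closed by O12–B bonding in concert with C–C bond formation in a bicyclo[3.3.1]-like transition state and opened again by hydrolysis on work-up. The C12 stereocentre is controlled by C8, because the tether can deliver the allyl unit only to the ring face anti to the C7-bearing substituent (delivery to the syn face would eclipse the forming C12–C13 bond with C8–C7), which should give 12S with the hydroxyl cis to the C7 chain. The tether also forces C8 into the pseudoaxial position of the chair, so with the ring face fixed the (R) configuration of the boron-bearing carbon places the pentyl group pseudoaxial and should translate into the Z C14=C15 geometry (the S reagent would give E), a matched pairing of substrate and reagent control. The required 1,2- over 1,4-addition and bonding through the unsubstituted allyl terminus are inherent to the closed allylboration transition state, the ester and vinyl chloride are inert to the neutral reagent, and intramolecular delivery should let the hindered enone carbonyl react at low temperature.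

Step 16
Reactants: 26 methyl (5Z,7S)-7-[(1S,2S,5S)-5-[(tert-butyldiphenylsilyl)oxy]-4-chloro-2-hydroxy-2-[(2Z)-oct-2-en-1-yl]cyclopent-3-en-1-yl]-7-hydroxyhept-5-enoate
Product: 27 methyl (5Z,7S)-7-acetoxy-7-[(1S,2S,5S)-5-[(tert-butyldiphenylsilyl)oxy]-4-chloro-2-hydroxy-2-[(2Z)-oct-2-en-1-yl]cyclopent-3-en-1-yl]hept-5-enoate
Conditions: Ac2O, pyridine, DMAP (cat.), CH2Cl2, 0 °C
Reagents that add atoms: acetic anhydride, CC(=O)OC(C)=O
Why: DMAP-catalysed acetylation should take the secondary C7 alcohol and leave the tertiary C12 alcohol free at 0 °C.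

Step 17
Reactants: 27 methyl (5Z,7S)-7-acetoxy-7-[(1S,2S,5S)-5-[(tert-butyldiphenylsilyl)oxy]-4-chloro-2-hydroxy-2-[(2Z)-oct-2-en-1-yl]cyclopent-3-en-1-yl]hept-5-enoate
Product: 28 methyl (5Z,7S)-7-acetoxy-7-[(1R,2S,5S)-4-chloro-2,5-dihydroxy-2-[(2Z)-oct-2-en-1-yl]cyclopent-3-en-1-yl]hept-5-enoate
Conditions: TBAF, AcOH (1:1), THF, 0 °C to rt
Reagents that add atoms: none
Why: Fluoride-mediated desilylation buffered with acetic acid should free the C9 alcohol without acetate migration or ionisation of the tertiary allylic alcohol (the C8 descriptor changes only because the priorities change).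

Step 18
Reactants: 28 methyl (5Z,7S)-7-acetoxy-7-[(1R,2S,5S)-4-chloro-2,5-dihydroxy-2-[(2Z)-oct-2-en-1-yl]cyclopent-3-en-1-yl]hept-5-enoate
Product: 29 punaglandin 8, methyl (5Z,7S)-7-acetoxy-7-[(1R,2S)-4-chloro-2-hydroxy-2-[(2Z)-oct-2-en-1-yl]-5-oxocyclopent-3-en-1-yl]hept-5-enoate
Conditions: Dess–Martin periodinane, NaHCO3, CH2Cl2, 0 °C
Reagents that add atoms: none
Why: Dess–Martin oxidation of the secondary allylic C9 alcohol gives the α-chloroenone under buffered, non-basic conditions that should avoid E1cB loss of the β-acetoxy group and epimerisation at C8, while the tertiary alcohol cannot be oxidised.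

## Compound list

1 | (R)-4-[(tert-butyldimethylsilyl)oxy]cyclopent-2-en-1-one | O=C1C=C[C@H](O[Si](C)(C)C(C)(C)C)C1 | starting material
2 | (R)-4-[(tert-butyldimethylsilyl)oxy]-2-chlorocyclopent-2-en-1-one | O=C1C(Cl)=C[C@H](O[Si](C)(C)C(C)(C)C)C1 | intermediate
3 | (1S,4R)-4-[(tert-butyldimethylsilyl)oxy]-2-chlorocyclopent-2-en-1-ol | O[C@@H]1C(Cl)=C[C@H](O[Si](C)(C)C(C)(C)C)C1 | intermediate
4 | tert-butyl{[(1S,4R)-4-[(tert-butyldimethylsilyl)oxy]-2-chlorocyclopent-2-en-1-yl]oxy}diphenylsilane | CC(C)(C)[Si](C)(C)O[C@H]1C=C(Cl)[C@@H](O[Si](c2ccccc2)(c2ccccc2)C(C)(C)C)C1 | intermediate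
5 | (1R,4S)-4-[(tert-butyldiphenylsilyl)oxy]-3-chlorocyclopent-2-en-1-ol | O[C@H]1C=C(Cl)[C@@H](O[Si](c2ccccc2)(c2ccccc2)C(C)(C)C)C1 | intermediate
6 | (S)-4-[(tert-butyldiphenylsilyl)oxy]-3-chlorocyclopent-2-en-1-one | O=C1C=C(Cl)[C@@H](O[Si](c2ccccc2)(c2ccccc2)C(C)(C)C)C1 | intermediate
7 | hex-5-ynoic acid | C#CCCCC(=O)O | starting material
8 | dilithiated hex-5-ynoic acid (lithium 6-lithiohex-5-ynoate) | [Li]C#CCCCC(=O)O[Li] | intermediate
9 | 7-hydroxyhept-5-ynoic acid | OCC#CCCCC(=O)O | intermediate
10 | methyl 7-hydroxyhept-5-ynoate | COC(=O)CCCC#CCO | intermediate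
11 | methyl (Z)-7-hydroxyhept-5-enoate | COC(=O)CCC/C=C\CO | intermediate
12 | methyl (Z)-7-oxohept-5-enoate | COC(=O)CCC/C=C\C=O | intermediate
13 | lithium enolate of 6 (lithium (S)-4-[(tert-butyldiphenylsilyl)oxy]-3-chlorocyclopenta-1,5-dien-1-olate, cross-conjugated) | [Li]OC1=C[C@H](O[Si](c2ccccc2)(c2ccccc2)C(C)(C)C)C(Cl)=C1 | intermediate
14 | triisopropoxytitanium enolate of 6 | CC(C)O[Ti](OC(C)C)(OC(C)C)OC1=C[C@H](O[Si](c2ccccc2)(c2ccccc2)C(C)(C)C)C(Cl)=C1 | intermediate
15 | methyl (5Z,7S)-7-[(1S,5S)-5-[(tert-butyldiphenylsilyl)oxy]-4-chloro-2-oxocyclopent-3-en-1-yl]-7-hydroxyhept-5-enoate | O=C1C=C(Cl)[C@@H](O[Si](c2ccccc2)(c2ccccc2)C(C)(C)C)[C@@H]1[C@H](/C=C\CCCC(=O)OC)O | intermediate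
16 | hexan-1-ol | CCCCCCO | starting material
17 | hexyl N,N-diisopropylcarbamate | CCCCCCOC(=O)N(C(C)C)C(C)C | intermediate
18 | 4,4,5,5-tetramethyl-2-vinyl-1,3,2-dioxaborolane | C=CB1OC(C)(C)C(C)(C)O1 | starting material
19 | (S)-1-lithiohexyl N,N-diisopropylcarbamate (sparteine complex) | CCCCC[C@H]([Li])OC(=O)N(C(C)C)C(C)C | intermediate
20 | lithium (S)-[1-(diisopropylcarbamoyloxy)hexyl](vinyl)pinacolatoborate | [Li+].CCCCC[C@H]([B-]1(C=C)OC(C)(C)C(C)(C)O1)OC(=O)N(C(C)C)C(C)C | intermediate
21 | (R)-4,4,5,5-tetramethyl-2-(oct-1-en-3-yl)-1,3,2-dioxaborolane | CCCCC[C@H](C=C)B1OC(C)(C)C(C)(C)O1 | intermediate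
22 | potassium (R)-trifluoro(oct-1-en-3-yl)borate | [K+].CCCCC[C@H](C=C)[B-](F)(F)F | intermediate
23 | (R)-oct-1-en-3-ylboronic acid | CCCCC[C@H](C=C)B(O)O | intermediate
24 | O7-bound mixed boronic monoester of 15 with 23 (C7–O–B(OH)–CH(C5H11)CH=CH2, boron-bearing carbon R) | O=C1C=C(Cl)[C@@H](O[Si](c2ccccc2)(c2ccccc2)C(C)(C)C)[C@@H]1[C@H](/C=C\CCCC(=O)OC)OB(O)[C@H](CCCCC)C=C | intermediate
25 | cyclic borate of 26 (2-hydroxy-1,3,2-dioxaborinane bridging O7 and O12) | CCCCC/C=C\C[C@@]1(O2)C=C(Cl)[C@@H](O[Si](c3ccccc3)(c3ccccc3)C(C)(C)C)[C@@H]1[C@H](/C=C\CCCC(=O)OC)OB2O | intermediate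
26 | methyl (5Z,7S)-7-[(1S,2S,5S)-5-[(tert-butyldiphenylsilyl)oxy]-4-chloro-2-hydroxy-2-[(2Z)-oct-2-en-1-yl]cyclopent-3-en-1-yl]-7-hydroxyhept-5-enoate | CCCCC/C=C\C[C@@]1(O)C=C(Cl)[C@@H](O[Si](c2ccccc2)(c2ccccc2)C(C)(C)C)[C@@H]1[C@H](/C=C\CCCC(=O)OC)O | intermediate
27 | methyl (5Z,7S)-7-acetoxy-7-[(1S,2S,5S)-5-[(tert-butyldiphenylsilyl)oxy]-4-chloro-2-hydroxy-2-[(2Z)-oct-2-en-1-yl]cyclopent-3-en-1-yl]hept-5-enoate | CCCCC/C=C\C[C@@]1(O)C=C(Cl)[C@@H](O[Si](c2ccccc2)(c2ccccc2)C(C)(C)C)[C@@H]1[C@H](/C=C\CCCC(=O)OC)OC(C)=O | intermediate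
28 | methyl (5Z,7S)-7-acetoxy-7-[(1R,2S,5S)-4-chloro-2,5-dihydroxy-2-[(2Z)-oct-2-en-1-yl]cyclopent-3-en-1-yl]hept-5-enoate | CCCCC/C=C\C[C@@]1(O)C=C(Cl)[C@@H](O)[C@@H]1[C@H](/C=C\CCCC(=O)OC)OC(C)=O | intermediate
29 | punaglandin 8, methyl (5Z,7S)-7-acetoxy-7-[(1R,2S)-4-chloro-2-hydroxy-2-[(2Z)-oct-2-en-1-yl]-5-oxocyclopent-3-en-1-yl]hept-5-enoate | CCCCC/C=C\C[C@@]1(O)C=C(Cl)C(=O)[C@@H]1[C@H](/C=C\CCCC(=O)OC)OC(C)=O | target

## Step count and risks

Total step count: 18. Longest linear sequence: 10 steps (steps 1–5, 10, 15–18, from 1).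

**Step 15 (key step).** The allyl group may be transferred through an untethered, bimolecular pathway, or the allylboron unit may undergo a 1,3-boratropic shift before transfer; either would erode the Z/E ratio and the facial control. The 3-chloroallylic tertiary alcohol of the product may also ionise if the medium turns acidic. The fallback sets out from 15 and comes back at 26. Compound 15 is allylated under Barbier conditions (allyl bromide, indium powder, THF/H2O, rt), where chelation between the C7 hydroxyl and the C12 carbonyl should again direct the allyl group anti to the C8 substituent, to give the 12-allyl diol F1. The pentyl terminus is then attached by Z-selective cross-metathesis with hept-1-ene (cyclometalated ruthenium Z-selective catalyst, THF, 35 °C, static vacuum to remove ethylene), which gives 26. Here the Z geometry is set by the catalyst and no longer by the boron stereocentre.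

**Step 10 (aldol).** Silyloxide may be lost from the α'-enolate by β-elimination during the lithium-to-titanium exchange, and the syn/anti control at C7 may be insufficient. The fallback sets out from 6 and 12 and comes back at 27. The lithium enolate 13 alone (LDA, THF, −78 °C, no titanium) adds to 12 through the Zimmerman–Traxler chair of an (E)-enolate, which should favour the anti aldol, the C7 epimer F2. The boron-tethered allyl transfer is then run on F2 exactly as in step 15 (C8, not C7, decides the ring face), passing through the epimeric tethered boronate F3 and the epimeric cyclic borate F4 to the 7-epi diol F5. A Mitsunobu reaction with acetic acid (PPh3, DIAD, toluene, 0 °C) on F5 then installs the acetate with inversion at C7 and gives 27 directly; the tertiary C12 alcohol does not react.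

**Step 14 (free boronic acid).** Configurational and positional integrity may be lost through 1,3-boratropic shift, and the free α-substituted allylboronic acid may oxidise during liberation and handling. The fallback sets out from 22 and 15 and comes back at 26, and makes the tether by B–F/O–Si exchange without ever liberating the acid. Compound 15 is silylated (TMSCl, imidazole, CH2Cl2, 0 °C) to the C7 trimethylsilyl ether F6. In a second flask 22 is treated with BF3·OEt2 (CH2Cl2, −78 °C), which precipitates KBF4 and gives the allyldifluoroborane F7. Addition of F6 at −78 °C should exchange Si–O for B–O with loss of Me3SiF, giving the fluoroborane tether F8, which transfers its allyl group as in step 15 to the cyclic fluoroborate F9. Cold aqueous NaHCO3 then releases 26.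

## Further compounds

F1 | step 15 | methyl (5Z,7S)-7-[(1S,2S,5S)-2-allyl-5-[(tert-butyldiphenylsilyl)oxy]-4-chloro-2-hydroxycyclopent-3-en-1-yl]-7-hydroxyhept-5-enoate | C=CC[C@@]1(O)C=C(Cl)[C@@H](O[Si](c2ccccc2)(c2ccccc2)C(C)(C)C)[C@@H]1[C@H](/C=C\CCCC(=O)OC)O
F2 | step 10 | methyl (5Z,7R)-7-[(1S,5S)-5-[(tert-butyldiphenylsilyl)oxy]-4-chloro-2-oxocyclopent-3-en-1-yl]-7-hydroxyhept-5-enoate (7-epi-15) | O=C1C=C(Cl)[C@@H](O[Si](c2ccccc2)(c2ccccc2)C(C)(C)C)[C@@H]1[C@@H](/C=C\CCCC(=O)OC)O
F3 | step 10 | O7-bound mixed boronic monoester of F2 with 23 (7-epi-24) | O=C1C=C(Cl)[C@@H](O[Si](c2ccccc2)(c2ccccc2)C(C)(C)C)[C@@H]1[C@@H](/C=C\CCCC(=O)OC)OB(O)[C@H](CCCCC)C=C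
F4 | step 10 | cyclic borate of F5 (7-epi-25) | CCCCC/C=C\C[C@@]1(O2)C=C(Cl)[C@@H](O[Si](c3ccccc3)(c3ccccc3)C(C)(C)C)[C@@H]1[C@@H](/C=C\CCCC(=O)OC)OB2O
F5 | step 10 | methyl (5Z,7R)-7-[(1S,2S,5S)-5-[(tert-butyldiphenylsilyl)oxy]-4-chloro-2-hydroxy-2-[(2Z)-oct-2-en-1-yl]cyclopent-3-en-1-yl]-7-hydroxyhept-5-enoate (7-epi-26) | CCCCC/C=C\C[C@@]1(O)C=C(Cl)[C@@H](O[Si](c2ccccc2)(c2ccccc2)C(C)(C)C)[C@@H]1[C@@H](/C=C\CCCC(=O)OC)O
F6 | step 14 | methyl (5Z,7S)-7-[(1S,5S)-5-[(tert-butyldiphenylsilyl)oxy]-4-chloro-2-oxocyclopent-3-en-1-yl]-7-[(trimethylsilyl)oxy]hept-5-enoate | O=C1C=C(Cl)[C@@H](O[Si](c2ccccc2)(c2ccccc2)C(C)(C)C)[C@@H]1[C@H](/C=C\CCCC(=O)OC)O[Si](C)(C)C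
F7 | step 14 | (R)-difluoro(oct-1-en-3-yl)borane | CCCCC[C@H](C=C)B(F)F
F8 | step 14 | O7-bound fluoro(oct-1-en-3-yl)borane ester of 15 (fluoro analogue of 24) | O=C1C=C(Cl)[C@@H](O[Si](c2ccccc2)(c2ccccc2)C(C)(C)C)[C@@H]1[C@H](/C=C\CCCC(=O)OC)OB(F)[C@H](CCCCC)C=C
F9 | step 14 | cyclic fluoroborate of 26 (2-fluoro-1,3,2-dioxaborinane bridging O7 and O12) | CCCCC/C=C\C[C@@]1(O2)C=C(Cl)[C@@H](O[Si](c3ccccc3)(c3ccccc3)C(C)(C)C)[C@@H]1[C@H](/C=C\CCCC(=O)OC)OB2F
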